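Assumption: in step 5 the (R,R)-ligand with the (Z)-carbonate is taken to give the (S)-ether, as Trost's working model for phenol O-allylation predicts; if the first run gives the (R)-ether, the (S,S)-ligand is used with nothing else changed.

## Retrosynthetic overview

1. Target ⇐ desilylation; the C8'–C9' bond and the (S)-carbinol centre ⇐ lithiation–borylation–oxidation of an (R)-secondary allylic carbamate with a homoprenyl boronic ester. The carbinol carbon is used as an α-oxygenated allyl-lithium (Hoppe homoenolate-type reagent), i.e. as a nucleophile.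
2. Carbamate ⇐ Pd-catalysed alkenyl–allyl coupling (C5'–C6') of an alkenylzirconocene from (R)-but-3-yn-2-yl carbamate with a chromene allylic chloride.
3. Allylic chloride ⇐ SeO2 oxidation and chlorination of the (E)-methyl group of a 2-homoprenyl chromene.
4. Chromene ⇐ ring-closing metathesis (the pyran is the only ring formed; the benzene ring is bought) ⇐ Pd asymmetric O-allylation of a 2-vinylphenol with neryl methyl carbonate, which sets C2.
5. Vinylphenol ⇐ methylhydroquinone by silylation, ortho-formylation and Wittig methylenation.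

Side-chain locants carry primes (C1' is bonded to C2 of the chromene). Compounds 8–22 are 2H-chromenes and are kept away from strong light and acid, because ring opening would racemise C2.

## Route

Step 1
Reactants: 1 2-methylhydroquinone
Product: 2 2-methyl-4-[(triisopropylsilyl)oxy]phenol
Conditions: TIPSCl (1.0 equiv), imidazole, DMF, 0 °C
Reagents that add atoms: triisopropylsilyl chloride, CC(C)[Si](Cl)(C(C)C)C(C)C
Why: Selective O-silylation; the bulky silyl chloride takes the OH that has no ortho substituent and leaves the OH next to the methyl group free.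

Step 2
Reactants: 2 2-methyl-4-[(triisopropylsilyl)oxy]phenol
Product: 3 2-hydroxy-3-methyl-5-[(triisopropylsilyl)oxy]benzaldehyde
Conditions: MgCl2, Et3N, (CH2O)n, MeCN, reflux
Reagents that add atoms: paraformaldehyde (formaldehyde), C=O
Why: Skattebøl (Casnati-type) magnesium-phenoxide ortho-formylation; the para position is blocked and only one ortho position is free, so a single aldehyde forms.

Step 3
Reactants: 3 2-hydroxy-3-methyl-5-[(triisopropylsilyl)oxy]benzaldehyde
Product: 4 2-ethenyl-6-methyl-4-[(triisopropylsilyl)oxy]phenol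
Conditions: Ph3PCH3Br (2.2 equiv), NaHMDS (2.2 equiv), THF, 0 °C to rt
Reagents that add atoms: methyltriphenylphosphonium bromide, C[P+](c1ccccc1)(c1ccccc1)c1ccccc1.[Br-]
Why: Wittig methylenation of the salicylaldehyde; the first equivalent of ylide forms the phenoxide and the second olefinates.

Step 4
Reactants: 5 nerol
Product: 6 neryl methyl carbonate
Conditions: ClCO2Me, pyridine, CH2Cl2, 0 °C
Reagents that add atoms: methyl chloroformate, COC(=O)Cl
Why: O-acylation of the primary allylic alcohol; the Z-alkene is untouched.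

Step 5
Reactants: 4 2-ethenyl-6-methyl-4-[(triisopropylsilyl)oxy]phenol; 6 neryl methyl carbonate
Product: 7 [4-{[(3S)-3,7-dimethylocta-1,6-dien-3-yl]oxy}-3-ethenyl-5-methylphenoxy]triisopropylsilane
Conditions: Pd2(dba)3·CHCl3 (2 mol%), (R,R)-DACH-phenyl Trost ligand (6 mol%), CH2Cl2 (0.05 M), rt
Reagents that add atoms: none
Why: Trost Pd-catalysed asymmetric allylic alkylation of a phenol; the phenoxide attacks the more substituted terminus of the π-allyl-Pd complex inside the chiral ligand pocket, which gives the tertiary (linalyl-type) ether and sets the future C2 as (S).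

Step 6
Reactants: 7 [4-{[(3S)-3,7-dimethylocta-1,6-dien-3-yl]oxy}-3-ethenyl-5-methylphenoxy]triisopropylsilane
Product: 8 (2S)-2,8-dimethyl-2-(4-methylpent-3-en-1-yl)-6-[(triisopropylsilyl)oxy]-2H-chromene
Conditions: Grubbs II (3 mol%), CH2Cl2 (0.01 M), 40 °C
Reagents that add atoms: none
Why: Ring-closing metathesis; the carbene loads on the styrene vinyl and closes the six-membered ring onto the neighbouring vinyl group faster than it engages the trisubstituted alkene, and the C2–O bond is never broken, so (S) is kept.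

Step 7
Reactants: 8 (2S)-2,8-dimethyl-2-(4-methylpent-3-en-1-yl)-6-[(triisopropylsilyl)oxy]-2H-chromene
Product: 9 (2E)-5-[(2S)-2,8-dimethyl-6-(triisopropylsilyloxy)-2H-chromen-2-yl]-2-methylpent-2-en-1-ol
Conditions: SeO2 (0.3 equiv), t-BuOOH (2.5 equiv), salicylic acid (0.1 equiv), CH2Cl2, 0 °C to rt
Reagents that add atoms: selenium dioxide (catalytic oxygen carrier), O=[Se]=O; tert-butyl hydroperoxide (terminal oxygen source), CC(C)(C)OO
Why: Sharpless catalytic SeO2 allylic oxidation (ene reaction then [2,3]-shift), which hydroxylates only the (E)-methyl group of the terminal trisubstituted alkene and so fixes the 3'E geometry.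

Step 8
Reactants: 9 (2E)-5-[(2S)-2,8-dimethyl-6-(triisopropylsilyloxy)-2H-chromen-2-yl]-2-methylpent-2-en-1-ol
Product: 10 (2S)-2-[(3E)-5-chloro-4-methylpent-3-en-1-yl]-2,8-dimethyl-6-[(triisopropylsilyl)oxy]-2H-chromene
Conditions: MsCl, LiCl, 2,4,6-collidine, DMF, 0 °C
Reagents that add atoms: lithium chloride, [Li+].[Cl-]; methanesulfonyl chloride (its chloride is an equivalent source), CS(Cl)(=O)=O
Why: Collington–Meyers chlorination; the mesylate formed in situ is displaced by chloride in an SN2 reaction at the primary carbon without allylic transposition.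

Step 9
Reactants: 11 (R)-but-3-yn-2-ol
Product: 12 (2R)-but-3-yn-2-yl N,N-diisopropylcarbamate
Conditions: i-Pr2NCOCl, Et3N, CH2Cl2, reflux
Reagents that add atoms: N,N-diisopropylcarbamoyl chloride, CC(C)N(C(C)C)C(Cl)=O
Why: O-carbamoylation that leaves the chiral-pool stereocentre untouched and installs the directing group needed for the later lithiation.

Step 10
Reactants: 12 (2R)-but-3-yn-2-yl N,N-diisopropylcarbamate; 10 (2S)-2-[(3E)-5-chloro-4-methylpent-3-en-1-yl]-2,8-dimethyl-6-[(triisopropylsilyl)oxy]-2H-chromene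
Product: 14 (2R,3E,6E)-9-[(2S)-2,8-dimethyl-6-(triisopropylsilyloxy)-2H-chromen-2-yl]-6-methylnona-3,6-dien-2-yl N,N-diisopropylcarbamate, via alkenylzirconocene 13 (not isolated)
Conditions: 12, Cp2Zr(H)Cl, THF, rt; then 10, Pd(PPh3)4 (5 mol%), THF, rt
Reagents that add atoms: none
Why: Schwartz hydrozirconation (syn, Zr at the terminal carbon) gives the (E)-alkenylzirconocene, and Negishi-type Pd-catalysed alkenyl–allyl coupling joins it to the primary allylic terminus with retention of both alkene geometries to give the 1,4-diene.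

Step 11
Reactants: 15 5-bromo-2-methylpent-2-ene
Product: 17 4,4,5,5-tetramethyl-2-(4-methylpent-3-en-1-yl)-1,3,2-dioxaborolane, via Grignard reagent 16 (not isolated)
Conditions: Mg, THF, rt; then i-PrOBpin, −78 °C to rt; aq. NH4Cl
Reagents that add atoms: 2-isopropoxy-4,4,5,5-tetramethyl-1,3,2-dioxaborolane, CC(C)OB1OC(C)(C)C(C)(C)O1
Why: Grignard formation and borylation by displacement of isopropoxide from boron.

Step 12
Reactants: 14 (2R,3E,6E)-9-[(2S)-2,8-dimethyl-6-(triisopropylsilyloxy)-2H-chromen-2-yl]-6-methylnona-3,6-dien-2-yl N,N-diisopropylcarbamate; 17 4,4,5,5-tetramethyl-2-(4-methylpent-3-en-1-yl)-1,3,2-dioxaborolane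
Product: 21 (6S,7E,10E)-13-[(2S)-2,8-dimethyl-6-(triisopropylsilyloxy)-2H-chromen-2-yl]-2,6,10-trimethyltrideca-2,7,10-trien-6-ol, via lithiated carbamate 18 (not isolated), via boronate complex 19 (not isolated), via tertiary boronic ester 20 (not isolated)
Conditions: s-BuLi (1.2 equiv), TMEDA, Et2O, −78 °C; then 17 (1.5 equiv), −78 °C to rt; then NaOH, H2O2, THF, 0 °C to rt
Reagents that add atoms: hydrogen peroxide, OO
Why: Hoppe–Aggarwal lithiation–borylation of a secondary allylic carbamate; carbamate-directed α-deprotonation with retention gives a configurationally stable α-oxy allyl-lithium (the carbinol carbon as nucleophile), the boronic ester is captured at the α-carbon with retention, the homoprenyl group undergoes a stereospecific 1,2-metallate shift anti to the leaving carbamate to form the C8'–C9' bond, and oxidation with retention gives the (S)-tertiary allylic alcohol (homoprenyl in the place of H, OH in the place of the carbamate).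

Step 13
Reactants: 21 (6S,7E,10E)-13-[(2S)-2,8-dimethyl-6-(triisopropylsilyloxy)-2H-chromen-2-yl]-2,6,10-trimethyltrideca-2,7,10-trien-6-ol
Product: 22 (2S)-2-[(3E,6E,8S)-8-hydroxy-4,8,12-trimethyltrideca-3,6,11-trien-1-yl]-2,8-dimethyl-2H-chromen-6-ol
Conditions: TBAF, AcOH, THF, 0 °C
Reagents that add atoms: none
Why: Fluoride-induced cleavage of the aryl silyl ether under buffered conditions that leave the tertiary allylic alcohol, the skipped diene and the chromene untouched.

## Compound list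

1 | 2-methylhydroquinone (2-methylbenzene-1,4-diol) | Cc1cc(O)ccc1O | starting material
2 | 2-methyl-4-[(triisopropylsilyl)oxy]phenol | Cc1cc(O[Si](C(C)C)(C(C)C)C(C)C)ccc1O | intermediate
3 | 2-hydroxy-3-methyl-5-[(triisopropylsilyl)oxy]benzaldehyde | Cc1cc(O[Si](C(C)C)(C(C)C)C(C)C)cc(C=O)c1O | intermediate
4 | 2-ethenyl-6-methyl-4-[(triisopropylsilyl)oxy]phenol | Cc1cc(O[Si](C(C)C)(C(C)C)C(C)C)cc(C=C)c1O | intermediate
5 | nerol, (2Z)-3,7-dimethylocta-2,6-dien-1-ol | CC(C)=CCC/C(C)=C\CO | starting material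
6 | neryl methyl carbonate, (2Z)-3,7-dimethylocta-2,6-dien-1-yl methyl carbonate | CC(C)=CCC/C(C)=C\COC(=O)OC | intermediate
7 | [4-{[(3S)-3,7-dimethylocta-1,6-dien-3-yl]oxy}-3-ethenyl-5-methylphenoxy]triisopropylsilane | C=C[C@](C)(CCC=C(C)C)Oc1c(C)cc(O[Si](C(C)C)(C(C)C)C(C)C)cc1C=C | intermediate
8 | (2S)-2,8-dimethyl-2-(4-methylpent-3-en-1-yl)-6-[(triisopropylsilyl)oxy]-2H-chromene | CC(C)=CCC[C@@]1(C)C=Cc2cc(O[Si](C(C)C)(C(C)C)C(C)C)cc(C)c2O1 | intermediate
9 | (2E)-5-[(2S)-2,8-dimethyl-6-(triisopropylsilyloxy)-2H-chromen-2-yl]-2-methylpent-2-en-1-ol | OC/C(C)=C/CC[C@@]1(C)C=Cc2cc(O[Si](C(C)C)(C(C)C)C(C)C)cc(C)c2O1 | intermediate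
10 | (2S)-2-[(3E)-5-chloro-4-methylpent-3-en-1-yl]-2,8-dimethyl-6-[(triisopropylsilyl)oxy]-2H-chromene | ClC/C(C)=C/CC[C@@]1(C)C=Cc2cc(O[Si](C(C)C)(C(C)C)C(C)C)cc(C)c2O1 | intermediate
11 | (R)-but-3-yn-2-ol | C#C[C@@H](C)O | starting material
12 | (2R)-but-3-yn-2-yl N,N-diisopropylcarbamate | C#C[C@@H](C)OC(=O)N(C(C)C)C(C)C | intermediate
13 | chlorobis(cyclopentadienyl)[(1E,3R)-3-(diisopropylcarbamoyloxy)but-1-en-1-yl]zirconium | C[C@@H](OC(=O)N(C(C)C)C(C)C)/C=C/[Zr](Cl)(C1C=CC=C1)C1C=CC=C1 | intermediate (not isolated)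
14 | (2R,3E,6E)-9-[(2S)-2,8-dimethyl-6-(triisopropylsilyloxy)-2H-chromen-2-yl]-6-methylnona-3,6-dien-2-yl N,N-diisopropylcarbamate | C[C@@H](OC(=O)N(C(C)C)C(C)C)/C=C/C/C(C)=C/CC[C@@]1(C)C=Cc2cc(O[Si](C(C)C)(C(C)C)C(C)C)cc(C)c2O1 | intermediate
15 | 5-bromo-2-methylpent-2-ene | CC(C)=CCCBr | starting material
16 | (4-methylpent-3-en-1-yl)magnesium bromide | CC(C)=CCC[Mg]Br | intermediate (not isolated)
17 | 4,4,5,5-tetramethyl-2-(4-methylpent-3-en-1-yl)-1,3,2-dioxaborolane | CC(C)=CCCB1OC(C)(C)C(C)(C)O1 | intermediate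
18 | α-lithiated carbamate of 14 (Li in the place of the carbinol H, retention) | C[C@@]([Li])(OC(=O)N(C(C)C)C(C)C)/C=C/C/C(C)=C/CC[C@@]1(C)C=Cc2cc(O[Si](C(C)C)(C(C)C)C(C)C)cc(C)c2O1 | intermediate (not isolated)
19 | lithium boronate complex (B in the place of Li, carbamate still on carbon) | C[C@@]([B-]3(CCC=C(C)C)OC(C)(C)C(C)(C)O3)(OC(=O)N(C(C)C)C(C)C)/C=C/C/C(C)=C/CC[C@@]1(C)C=Cc2cc(O[Si](C(C)C)(C(C)C)C(C)C)cc(C)c2O1.[Li+] | intermediate (not isolated)
20 | tertiary allylic pinacol boronic ester (R at the boron-bearing carbon by CIP) | C[C@@](CCC=C(C)C)(B3OC(C)(C)C(C)(C)O3)/C=C/C/C(C)=C/CC[C@@]1(C)C=Cc2cc(O[Si](C(C)C)(C(C)C)C(C)C)cc(C)c2O1 | intermediate (not isolated)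
21 | (6S,7E,10E)-13-[(2S)-2,8-dimethyl-6-(triisopropylsilyloxy)-2H-chromen-2-yl]-2,6,10-trimethyltrideca-2,7,10-trien-6-ol | CC(C)=CCC[C@](C)(O)/C=C/C/C(C)=C/CC[C@@]1(C)C=Cc2cc(O[Si](C(C)C)(C(C)C)C(C)C)cc(C)c2O1 | intermediate
22 | (2S)-2-[(3E,6E,8S)-8-hydroxy-4,8,12-trimethyltrideca-3,6,11-trien-1-yl]-2,8-dimethyl-2H-chromen-6-ol | CC(C)=CCC[C@](C)(O)/C=C/C/C(C)=C/CC[C@@]1(C)C=Cc2cc(O)cc(C)c2O1 | target

## Step count and risks

Total step count: 13. Longest linear sequence: 10 (steps 1, 2, 3, 5, 6, 7, 8, 10, 12, 13).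

The three steps most likely to fail:

Step 5 (asymmetric O-allylation). The phenol is 2,6-disubstituted and must attack a tertiary π-allyl terminus. The branched-to-linear ratio, the ee and the sense of induction are not secured by close precedent, and the product can re-ionise. The fallback sets out from 2 and comes back at 8. Phenol 2 is condensed with commercial citral (PhB(OH)2, catalytic propionic acid, toluene, reflux with water removal). Ortho-hydroxyalkylation, o-quinone methide formation and oxa-6π electrocyclisation give the racemic 2,8-dimethyl-2-(4-methylpent-3-en-1-yl)-6-[(triisopropylsilyl)oxy]-2H-chromene F1. Preparative chiral SFC then gives the (S)-enantiomer, which is 8. Compounds 3, 4, 6 and 7 are bypassed.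

Step 10 (hydrozirconation and Pd coupling). The Schwartz reagent may attack the carbamate, the γ-oxygenated alkenylzirconium may eliminate, and the allyl coupling may lose regio- or E/Z-fidelity. The fallback sets out from 10 (with 11) and comes back at 14. Free (R)-but-3-yn-2-ol 11 is coupled as its copper acetylide with chloride 10 (CuI, K2CO3, NaI, DMF, rt) to give the skipped enynol (2R,6E)-9-[(2S)-2,8-dimethyl-6-(triisopropylsilyloxy)-2H-chromen-2-yl]-6-methylnon-6-en-3-yn-2-ol F2. Hydroxyl-directed trans-hydroalumination with Red-Al (THF, 0 °C) gives the (E)-allylic alcohol (2R,3E,6E)-9-[(2S)-2,8-dimethyl-6-(triisopropylsilyloxy)-2H-chromen-2-yl]-6-methylnona-3,6-dien-2-ol F3. Carbamoylation (i-Pr2NCOCl, Et3N, CH2Cl2, reflux) then gives 14.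

Step 12 (late-stage lithiation–borylation). Possible failures are competing deprotonation at the doubly allylic CH2 or the aryl methyl, γ-borylation, a sluggish 1,2-shift of the hindered boronate, and erosion of configuration. The fallback sets out from 10 and comes back at 21; the carbinol centre then comes from a Sharpless epoxidation instead. Commercial geraniol is epoxidised (Ti(Oi-Pr)4, L-(+)-DET, t-BuOOH, 4 Å MS, CH2Cl2, −20 °C) to [(2S,3S)-3-methyl-3-(4-methylpent-3-en-1-yl)oxiran-2-yl]methanol F4. Appel chlorination (PPh3, CCl4, NaHCO3, reflux) gives (2R,3S)-2-(chloromethyl)-3-methyl-3-(4-methylpent-3-en-1-yl)oxirane F5. Double elimination with n-BuLi (3 equiv, THF, −40 °C) gives (3S)-3,7-dimethyloct-6-en-1-yn-3-ol F6 with the C–O stereocentre intact. Hydrozirconation of F6 (Cp2Zr(H)Cl, 2.2 equiv, THF) and Pd(PPh3)4-catalysed coupling with 10 gives 21 directly. Compounds 12–14 and 17–20 are bypassed.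

## Further compounds

F1 | step 5 | racemic 2,8-dimethyl-2-(4-methylpent-3-en-1-yl)-6-[(triisopropylsilyl)oxy]-2H-chromene | CC(C)=CCCC1(C)C=Cc2cc(O[Si](C(C)C)(C(C)C)C(C)C)cc(C)c2O1
F2 | step 10 | (2R,6E)-9-[(2S)-2,8-dimethyl-6-(triisopropylsilyloxy)-2H-chromen-2-yl]-6-methylnon-6-en-3-yn-2-ol | C[C@@H](O)C#CC/C(C)=C/CC[C@@]1(C)C=Cc2cc(O[Si](C(C)C)(C(C)C)C(C)C)cc(C)c2O1
F3 | step 10 | (2R,3E,6E)-9-[(2S)-2,8-dimethyl-6-(triisopropylsilyloxy)-2H-chromen-2-yl]-6-methylnona-3,6-dien-2-ol | C[C@@H](O)/C=C/C/C(C)=C/CC[C@@]1(C)C=Cc2cc(O[Si](C(C)C)(C(C)C)C(C)C)cc(C)c2O1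
F4 | step 12 | [(2S,3S)-3-methyl-3-(4-methylpent-3-en-1-yl)oxiran-2-yl]methanol | CC(C)=CCC[C@]1(C)O[C@H]1CO
F5 | step 12 | (2R,3S)-2-(chloromethyl)-3-methyl-3-(4-methylpent-3-en-1-yl)oxirane | CC(C)=CCC[C@]1(C)O[C@H]1CCl
F6 | step 12 | (3S)-3,7-dimethyloct-6-en-1-yn-3-ol | C#C[C@@](C)(O)CCC=C(C)C
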